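**Assumptions:** The acyl chain in the SMILES is 30 carbons including the carbonyl, so the target is 4-hydroxyphenethyl triacontanoate (tyrosol triacontanoate), C38H68O3. The molecule is achiral and has no stereocenters, so no stereochemistry needs to be set.

## Retrosynthetic overview
1. The only disconnection is the ester C(acyl)–O bond, which gives tyrosol (1) and triacontanoic (melissic) acid (2).
2. No rings need to be built, because the benzene ring is already in tyrosol.
3. The one issue is chemoselectivity: the primary aliphatic OH must be acylated and the phenolic OH left free. A lipase (CAL-B) does this without protecting groups, so the route is a single step.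

## Route

**Step 1**
Reactants: 1 (tyrosol, 2-(4-hydroxyphenyl)ethanol, 2.0 equiv); 2 (triacontanoic acid, 1.0 equiv)
Product: 3 (4-hydroxyphenethyl triacontanoate, the target)
Conditions: Novozym 435 (immobilized *Candida antarctica* lipase B, ~20 wt% relative to the acid), 4 Å molecular sieves, toluene/2-methyl-2-butanol (1:1), 65–70 °C, 48 h. Filter off enzyme and sieves while hot, concentrate, then remove excess tyrosol by trituration with hot water or MeOH and recrystallize or chromatograph.
Reagents that add atoms: none. The acid 2 is the acyl donor and is already listed as a reactant. The enzyme, sieves and solvents leave no atoms in the product, and water is the by-product.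
Why: CAL-B catalyzes direct esterification of primary aliphatic alcohols and does not acylate phenols, so only the primary CH2OH of tyrosol is esterified (lipase-catalyzed chemoselective esterification). Sieves remove water to drive the equilibrium, and the tertiary alcohol cosolvent dissolves tyrosol and is not a substrate for the enzyme.

**Checks**
- Atom balance: C8H10O2 (1) + C30H60O2 (2) → C38H68O3 (3) + H2O.
- Target match: 3 is CCCCCCCCCCCCCCCCCCCCCCCCCCCCCC(=O)OCCc1ccc(O)cc1, with a free para-phenol, an ethylene spacer and a C30 acyl ester.
- Functional groups: the phenol and aryl ring are untouched by the mild, neutral conditions, and the product ester is not hydrolyzed because water is removed.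
- Stereocenters: none exist in the target, so none can be scrambled.

## Compound list
1 | Tyrosol, 2-(4-hydroxyphenyl)ethanol | OCCc1ccc(O)cc1 | starting material
2 | Triacontanoic (melissic) acid | CCCCCCCCCCCCCCCCCCCCCCCCCCCCCC(=O)O | starting material
3 | 4-Hydroxyphenethyl triacontanoate (Basalethanolide B) | CCCCCCCCCCCCCCCCCCCCCCCCCCCCCC(=O)OCCc1ccc(O)cc1 | target

## Totals
- Total step count: 1
- Longest linear sequence: 1
- The route has only one step, so the three risks below are failure modes of that step rather than three separate steps.

1. **Low conversion from poor solubility of the C30 acid and slow enzyme kinetics.**
   - Fallback: change the acyl donor and activation. Convert 2 to triacontanoyl chloride (oxalyl chloride, cat. DMF) and acylate 2-(4-benzyloxyphenyl)ethanol with pyridine/DMAP in CH2Cl2 or THF. Then remove the benzyl group by H2, Pd/C in THF. This is a 2–3 step route.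
2. **Competing phenol acylation or diacylation, which would only arise under non-enzymatic conditions or from a nonselective enzyme batch.**
   - Fallback: use a phenol-blocked tyrosol, either 4-(TBSO)phenethyl alcohol with Steglich esterification (DCC, DMAP) followed by TBAF/AcOH, or the benzyl ether above. This converts the problem from chemoselectivity to protecting-group management.
3. **Purification: the product is a waxy, lipophilic solid that co-elutes with residual acid 2.**
   - Fallback: drive the reaction to full consumption of 2 by using more tyrosol, then wash with warm aqueous base to remove any trace acid. If that fails, switch to a transesterification route from methyl triacontanoate with tyrosol under lipase or Ti(OiPr)4 catalysis, which avoids leftover free acid.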